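The runs stem from a simulated flask on assumed constants; scatter was added.

The rate constants of this chemistry were unknown to me, so I began from the two earlier runs.

the same everywhere: starting material 20 mM

| flask | partner | remark | time |
|---|---|---|---|
| north-west | 6.3 mM | run made earlier |  |
| west | 42 mM | run made earlier |  |
| zeta | 5.00 mM |  | 15 h |
| alpha | 15.0 mM |  | 15 h |
| epsilon | 50.0 mM |  | 15 h |

| run | time / h | single product / % | starting material / % |
|---|---|---|---|
| north-west | 0.667 | 18.7 | 38.6 |
| north-west | 2.00 | 18.7 | 37.1 |
| north-west | 4.00 | 18.9 | 37.7 |
| north-west | 5.00 | 18.3 | 37.7 |
| north-west | 8.00 | 18.1 | 37.9 |
| west | 1.50 | 9.6 | 6.5 |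
| west | 3.00 | 8.9 | 7.8 |
| west | 5.00 | 8.3 | 7.3 |
| west | 6.00 | 9.6 | 7.8 |
| west | 8.00 | 8.9 | 7.3 |

(readings scatter by 0.5 percentage points)

1. amount of single product at the end, in percent of the starting material charged for zeta, alpha, epsilon, in this order
2. how that number moves from the first to the last of them (rises all the way / rises, then falls / hardly changes / falls all the way / falls, then rises)

- the numbers in the tables scatter by 0.5 percentage points (one standard deviation)
- "hardly changes" means that all values lie within two and a half points (for a concentration: within two and a half percent of the largest)

Zeta looks nearly the same as north-west: equal starting material, with partner at 5.00 mM against 6.3 mM. North-west read flat from 0.667 h onward, with starting material still at 37.9%. Its partner was charged at less than its starting material, so I took partner as the limiting reagent there and in zeta. From each run I then reckoned how much of the partner charged ended as single product, using the mean reading: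

north-west: 18.5% of 20 mM, on 6.3 mM of partner, gives 58.9%

west: 9.06% of 20 mM, on 42 mM of partner, gives 4.31%

This partner yield, the concentration of single product standing at the end per concentration of partner charged, was lower in west than in north-west. I read that as single product taking up partner itself. Zeta, with less partner than north-west, should keep at least north-west's yield, and epsilon, with more partner than west, at most west's:

zeta: 58.9% × 5.00 mM / 20 mM = 14.7% or somewhat above

epsilon: 4.31% × 50.0 mM / 20 mM = 10.8% or below

Zeta's figure is a floor and epsilon's a ceiling, and the floor lies higher than the ceiling. So I committed to a row that ends lower than it starts; I did not reckon alpha, and its place in the row stayed open.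

The forecast gave 20.5%, 13.5% and 8.4%, a row that falls all the way, on the ground that “More partner pulls material into the hidden complex”. Its first value lies above my floor and its last below my ceiling, so at the two ends it stands within my limits.

The flask gave 16.1%, 24.6% and 4.91%: the row rises, then falls.

    partner + single product → bis adduct + released group (k = 0.541 /M/s)
    partner + bis adduct → triple product + released group (k = 0.120 /M/s)
    partner + triple product → tetra adduct + released group (k = 0.340 /M/s)
    starting material ⇌ dormant form (K = 1.00, k = 8.54 × 10⁻⁴ /s)
    partner → decomposed reagent (k = 1.47 × 10⁻⁴ /s)
    starting material + partner → single product + released group (k = 0.324 /M/s)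

Partner reacted with single product at 0.541 /M/s and with starting material at 0.324 /M/s, a selectivity factor of 1.67. Weighted by what stood at 15.0 h, the claim of single product on partner over that of starting material was 0.674 in zeta and 1.72 in epsilon. In zeta, with partner at 0% of its charge, the partner yield came to 64.4%, above north-west's 58.9%. In epsilon, with partner at 0% of its charge, the partner yield came to 1.96%.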